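**Retrosynthetic overview**
1. The 1,3-dioxane ring D (west ketal C–O–east ketal C) is opened first in the retro sense: retro-oxa-Michael gives a west hemiketal, stored as methyl ketal 28, and an aromatic 4-pyranone ring E.
2. Structural handle: ring E (the 2,3-dihydro-4-pyranone) hides CH3–C(O)–CH–C(=O), an acetoacetyl fragment spanning the methyl-bearing east ketal carbon, the ring-fusion CH and the ketone carbon, and its C=C (alpha carbon with CH2O, beta carbon with the aryl) is the C3–C4 bond of a chroman-4-one enol. Ring E is therefore cut into acetylketene (from dioxinone 25) and 4-silyloxy-2H-chromene 13.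
3. 25 comes from chromone-3-carbaldehyde 20 and magnesiated 5-iodo-dioxinone. The enantioselective addition sets the carbinol carbon, the only independent stereocentre, and ketal exchange then closes the west pyran ring.
4. 20 and 13 both derive from acetophenone 9, made from 2,3-dihydroxybenzoic acid (C5 bromination, benzylation, Br to OH, ortho-iodination, Stille acetylation).
5. Ring order: west chromone and east chromanone rings, then the west ketal pyran ring, then pyranone ring E (key step), then dioxane ring D.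

Key step: step 17

Assumption: methyl ketal 25 is expected as a mixture of epimers at the methoxy-bearing carbon; the (3S) epimer is drawn and both are carried on, because that centre is re-equilibrated in step 18.

**Route**

Step 1
Reactants: 1 2,3-dihydroxybenzoic acid
Product: 2 5-bromo-2,3-dihydroxybenzoic acid
Conditions: Br2 (1.0 equiv), AcOH, 23 °C
Reagents that add atoms: bromine, BrBr
Why: Electrophilic aromatic bromination should go to C5, para to the 2-hydroxyl and meta to the carboxyl group, the one position on which all directing effects agree (as in salicylic acid).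

Step 2
Reactants: 2 5-bromo-2,3-dihydroxybenzoic acid; 3 benzyl bromide
Product: 4 benzyl 2,3-bis(benzyloxy)-5-bromobenzoate
Conditions: BnBr (3.5 equiv), K2CO3, DMF, 60 °C
Reagents that add atoms: benzyl bromide (3), BrCc1ccccc1
Why: Williamson etherification of both phenols and O-alkylation of the carboxylate proceed together under carbonate in DMF.

Step 3
Reactants: 4 benzyl 2,3-bis(benzyloxy)-5-bromobenzoate
Product: 6 benzyl 2,3-bis(benzyloxy)-5-hydroxybenzoate, via pinacol boronate 5 (not isolated)
Conditions: B2pin2, Pd(dppf)Cl2 (3 mol%), KOAc, dioxane, 90 °C; then H2O2 (30%), NaOH (1 M), THF, 0 °C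
Reagents that add atoms: bis(pinacolato)diboron, CC1(C)OB(OC1(C)C)B1OC(C)(C)C(C)(C)O1 (into 5); hydrogen peroxide, OO
Why: Miyaura borylation of the unhindered aryl bromide followed by boronate oxidation installs the oxygen that becomes the ring oxygen of both benzopyranones.

Step 4
Reactants: 6 benzyl 2,3-bis(benzyloxy)-5-hydroxybenzoate
Product: 7 benzyl 2,3-bis(benzyloxy)-5-hydroxy-6-iodobenzoate
Conditions: NIS (1.0 equiv), MeCN, 0 °C
Reagents that add atoms: N-iodosuccinimide, O=C1CCC(=O)N1I
Why: Electrophilic iodination of the phenol should favour C6, which is ortho to OH, para to the 3-benzyloxy group and not shielded by its benzyl arm, the same preference that places electrophiles between ester and alkoxy in 3,5-dialkoxybenzoates.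

Step 5
Reactants: 7 benzyl 2,3-bis(benzyloxy)-5-hydroxy-6-iodobenzoate
Product: 9 benzyl 2-acetyl-5,6-bis(benzyloxy)-3-hydroxybenzoate, via enol ether 8 (not isolated)
Conditions: Bu3SnC(OEt)=CH2, Pd(PPh3)4 (5 mol%), toluene, 100 °C; then 1 M HCl, THF, 23 °C
Reagents that add atoms: tributyl(1-ethoxyvinyl)stannane, CCCC[Sn](CCCC)(CCCC)C(=C)OCC; water, O
Why: Stille coupling with the 1-ethoxyvinyl stannane and hydrolysis of the enol ether is a Lewis-acid-free route to an aryl methyl ketone that spares the benzyl ethers.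

Step 6
Reactants: 9 benzyl 2-acetyl-5,6-bis(benzyloxy)-3-hydroxybenzoate
Product: 11 benzyl 6,7-bis(benzyloxy)-4-oxo-4H-chromene-5-carboxylate, via enaminone 10 (not isolated)
Conditions: DMF-DMA, toluene, 100 °C; then AcOH, 60 °C
Reagents that add atoms: N,N-dimethylformamide dimethyl acetal, COC(OC)N(C)C
Why: Condensation of the methyl ketone with DMF-DMA gives the o-hydroxyaryl enaminone, which cyclises in acid with loss of dimethylamine (enaminone synthesis of chromones free at C2 and C3).

Step 7
Reactants: 11 benzyl 6,7-bis(benzyloxy)-4-oxo-4H-chromene-5-carboxylate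
Product: 12 benzyl 6,7-bis(benzyloxy)-4-oxochromane-5-carboxylate
Conditions: LiBH(s-Bu)3 (1.1 equiv), THF, −78 °C; AcOH
Reagents that add atoms: none
Why: Conjugate (1,4) hydride addition of the bulky borohydride to the chromone gives the enolate, which is protonated cold to the chromanone, so that no C4 alkoxide is formed next to the peri ester.

Step 8
Reactants: 12 benzyl 6,7-bis(benzyloxy)-4-oxochromane-5-carboxylate
Product: 13 benzyl 6,7-bis(benzyloxy)-4-[(tert-butyldimethylsilyl)oxy]-2H-chromene-5-carboxylate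
Conditions: TBSOTf, Et3N, CH2Cl2, 0 °C
Reagents that add atoms: tert-butyldimethylsilyl triflate, CC(C)(C)[Si](C)(C)OS(=O)(=O)C(F)(F)F
Why: Soft enolisation and O-silylation; C3 is the only enolisable position, so a single silyl enol ether regioisomer should form.

Step 9
Reactants: 14 ethyl 2-(2-methyl-1,3-dioxolan-2-yl)acetate (fructone)
Product: 15 2-(2-methyl-1,3-dioxolan-2-yl)acetic acid
Conditions: LiOH, THF–H2O, 0 to 23 °C; then 1 M HCl to pH 4, 0 °C
Reagents that add atoms: lithium hydroxide, [Li+].[OH-]
Why: Ester saponification under basic conditions leaves the acid-sensitive dioxolane intact, and cold acidification to pH 4 frees the acid.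

Step 10
Reactants: 9 benzyl 2-acetyl-5,6-bis(benzyloxy)-3-hydroxybenzoate; 15 2-(2-methyl-1,3-dioxolan-2-yl)acetic acid
Product: 16 benzyl 2-acetyl-5,6-bis(benzyloxy)-3-{[2-(2-methyl-1,3-dioxolan-2-yl)acetyl]oxy}benzoate
Conditions: DCC, DMAP (10 mol%), CH2Cl2, 0 to 23 °C
Reagents that add atoms: none
Why: Steglich esterification acylates the hydrogen-bonded phenol under neutral conditions.

Step 11
Reactants: 16 benzyl 2-acetyl-5,6-bis(benzyloxy)-3-{[2-(2-methyl-1,3-dioxolan-2-yl)acetyl]oxy}benzoate
Product: 17 benzyl 5,6-bis(benzyloxy)-3-hydroxy-2-[4-(2-methyl-1,3-dioxolan-2-yl)-3-oxobutanoyl]benzoate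
Conditions: LiN(SiMe3)2 (2.5 equiv), THF, −78 to −20 °C; AcOH
Reagents that add atoms: none
Why: Baker–Venkataraman rearrangement, in which the kinetic methyl-ketone enolate attacks the neighbouring aryl ester through a six-membered transition state faster than the hindered benzyl ester.

Step 12
Reactants: 17 benzyl 5,6-bis(benzyloxy)-3-hydroxy-2-[4-(2-methyl-1,3-dioxolan-2-yl)-3-oxobutanoyl]benzoate
Product: 19 benzyl 6,7-bis(benzyloxy)-3-bromo-2-[(2-methyl-1,3-dioxolan-2-yl)methyl]-4-oxo-4H-chromene-5-carboxylate, via bromodiketone 18 (not isolated)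
Conditions: NBS (1.0 equiv), CH2Cl2, 0 °C; then TsOH·H2O (10 mol%), toluene, 4 Å MS, 80 °C
Reagents that add atoms: N-bromosuccinimide, O=C1CCC(=O)N1Br
Why: The enolised 1,3-diketone is brominated at its central carbon much faster than the arene, and anhydrous acid-catalysed cyclodehydration (as in 3-bromoflavone syntheses) then closes the chromone with the halogen fixed at C3 and the dioxolane intact.

Step 13
Reactants: 19 benzyl 6,7-bis(benzyloxy)-3-bromo-2-[(2-methyl-1,3-dioxolan-2-yl)methyl]-4-oxo-4H-chromene-5-carboxylate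
Product: 20 benzyl 6,7-bis(benzyloxy)-3-formyl-2-[(2-methyl-1,3-dioxolan-2-yl)methyl]-4-oxo-4H-chromene-5-carboxylate
Conditions: Pd(OAc)2 (2 mol%), di(1-adamantyl)-n-butylphosphine (6 mol%), CO/H2 (1:1, 5 bar), TMEDA, toluene, 100 °C
Reagents that add atoms: carbon monoxide, [C-]#[O+]
Why: Palladium-catalysed reductive carbonylation (formylation with CO/H2) of the activated alkenyl bromide, run with a homogeneous phosphine catalyst that should not hydrogenolyse benzyl groups.

Step 14
Reactants: 21 2,2,6-trimethyl-4H-1,3-dioxin-4-one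
Product: 22 5-iodo-2,2,6-trimethyl-4H-1,3-dioxin-4-one
Conditions: NIS, AcOH, 23 °C
Reagents that add atoms: N-iodosuccinimide, O=C1CCC(=O)N1I
Why: Electrophilic iodination at C5, the nucleophilic alpha carbon of the enol ether–lactone, gives a known iodide.

Step 15
Reactants: 22 5-iodo-2,2,6-trimethyl-4H-1,3-dioxin-4-one; 20 benzyl 6,7-bis(benzyloxy)-3-formyl-2-[(2-methyl-1,3-dioxolan-2-yl)methyl]-4-oxo-4H-chromene-5-carboxylate
Product: 24 benzyl 6,7-bis(benzyloxy)-3-[(R)-hydroxy(2,2,6-trimethyl-4-oxo-4H-1,3-dioxin-5-yl)methyl]-2-[(2-methyl-1,3-dioxolan-2-yl)methyl]-4-oxo-4H-chromene-5-carboxylate, via alkenylmagnesium chloride 23 (not isolated)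
Conditions: iPrMgCl·LiCl, THF, −40 °C; Ti(OiPr)4 (3 equiv), CH2Cl2, −78 °C; then 20, (S)-H8-BINOL (10 mol%), 0 °C
Reagents that add atoms: none
Why: Iodine–magnesium exchange gives the known alkenyl Grignard 23, and after transmetalation a titanium H8-BINOLate catalyses its 1,2-addition to the aldehyde (catalytic enantioselective Grignard–titanium aryl/alkenyl transfer), where the catalyst only has to tell the formyl H from the chromonyl group and the (S)-ligand is expected, by analogy with titanium BINOLate additions, to direct attack to the Si face and give the (R)-carbinol.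

Step 16
Reactants: 24 the (R)-carbinol from step 15
Product: 25 benzyl (1R,3S)-7,8-bis(benzyloxy)-3-methoxy-3-methyl-10-oxo-1-(2,2,6-trimethyl-4-oxo-4H-1,3-dioxin-5-yl)-4,10-dihydro-1H,3H-pyrano[4,3-b]chromene-9-carboxylate
Conditions: CSA (10 mol%), MeOH, 23 °C
Reagents that add atoms: methanol, CO
Why: Acid-catalysed transketalisation in which the carbinol oxygen captures the oxocarbenium ion of the exchanging ketal in a six-membered ring; the carbinol C–O bond is not broken, so its configuration is kept.

Step 17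
Reactants: 25 west methyl ketal carrying the dioxinone; 13 benzyl 6,7-bis(benzyloxy)-4-[(tert-butyldimethylsilyl)oxy]-2H-chromene-5-carboxylate
Product: 28 benzyl (1S,3S)-7,8-bis(benzyloxy)-1-{8,9-bis(benzyloxy)-10-[(benzyloxy)carbonyl]-2-methyl-4-oxo-4H,5H-pyrano[3,2-c]chromen-3-yl}-3-methoxy-3-methyl-10-oxo-4,10-dihydro-1H,3H-pyrano[4,3-b]chromene-9-carboxylate, via acetylketene 26 (not isolated), via silyloxydihydropyranone 27 (not isolated)
Conditions: 13 (3 equiv), toluene, 110 °C; then CSA (cat.), MeOH, 23 °C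
Reagents that add atoms: none
Why: At 110 °C the dioxinone ring of 25 undergoes a retro-[4+2] loss of acetone and unmasks acetylketene 26, in which the west tricycle sits on the carbon between the two carbonyl groups. The electron-rich CH carbon (C3) of silyl enol ether 13 bonds to the ketene carbon and the acetyl oxygen bonds to the silyloxy-bearing C4, a [4+2] hetero-Diels–Alder closure of the six-membered ring E that gives 27, and acid-promoted loss of tert-butyldimethylsilanol aromatises it to the 4-pyranone 28. The closest known chemistry is the thermolysis of 1,3-dioxin-4-ones to acylketenes and their cycloaddition with enol ethers, silyl enol ethers and enamines to give 4-pyranones. No lasting stereocentre is made (the two ring-fusion centres of 27 vanish on elimination) and the carbinol centre, which carries no enolisable hydrogen, stays untouched under these neutral conditions. The step needs regioselective intermolecular capture of the ketene: the polarity of the silyl enol ether fixes the orientation, the ketal is masked as its methyl ether so the molecule has no OH that could add to the ketene, and a threefold excess of 13 keeps bimolecular capture ahead of ketene self-condensation.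

Step 18
Reactants: 28 hexabenzyl pyranone methyl ketal
Product: 30 hexabenzyl bis-ketal (the target with its four phenols and two acids benzylated), via hemiketal 29 (not isolated)
Conditions: 1 M HCl, THF, 23 to 40 °C
Reagents that add atoms: water, O
Why: Proposed new method: aqueous acid exchanges the methyl ketal for hemiketal 29, which equilibrates through its oxocarbenium ion to the epimer with OH syn to the pyranone; that OH then adds in conjugate fashion to the methyl-bearing C2 of the protonated 4-pyranone, forming the O–C bond of the six-membered dioxane ring D, and the dienol is protonated at the alpha carbon; the tether through the west ketal carbon and the carbinol carbon lets the oxygen reach C2 only from the face that leaves ring E on the convex side of the new 2,8-dioxabicyclo[3.3.1]nonane (ketal methyl endo), which sets the east ketal centre, while the enolisable alpha CH should settle under equilibration into the cis D/E fusion; the closest known chemistry is the acid-catalysed intramolecular oxa-Michael addition of hydroxyl groups to enones and chromones and acid-driven bicyclic ketalisation.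

Step 19
Reactants: 30 hexabenzyl bis-ketal
Product: 31 CNP0230818.1 (target; west ketal R, carbinol CH S, ring-E alpha CH S, east ketal S)
Conditions: H2 (1 atm), 10% Pd/C, EtOAc–MeOH, 23 °C
Reagents that add atoms: none
Why: Hydrogenolysis removes the four benzyl ethers and two benzyl esters under neutral conditions that should leave the tetrasubstituted enone and chromone double bonds and both ketals unchanged.

**Compound list**
1 | 2,3-dihydroxybenzoic acid | O=C(O)c1cccc(O)c1O | starting material
2 | 5-bromo-2,3-dihydroxybenzoic acid | O=C(O)c1cc(Br)cc(O)c1O | intermediate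
3 | benzyl bromide | BrCc1ccccc1 | starting material
4 | benzyl 2,3-bis(benzyloxy)-5-bromobenzoate | O=C(OCc1ccccc1)c1cc(Br)cc(OCc2ccccc2)c1OCc1ccccc1 | intermediate
5 | benzyl 2,3-bis(benzyloxy)-5-(4,4,5,5-tetramethyl-1,3,2-dioxaborolan-2-yl)benzoate | O=C(OCc1ccccc1)c1cc(B2OC(C)(C)C(C)(C)O2)cc(OCc2ccccc2)c1OCc1ccccc1 | intermediate (not isolated)
6 | benzyl 2,3-bis(benzyloxy)-5-hydroxybenzoate | O=C(OCc1ccccc1)c1cc(O)cc(OCc2ccccc2)c1OCc1ccccc1 | intermediate
7 | benzyl 2,3-bis(benzyloxy)-5-hydroxy-6-iodobenzoate | O=C(OCc1ccccc1)c1c(I)c(O)cc(OCc2ccccc2)c1OCc1ccccc1 | intermediate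
8 | benzyl 2,3-bis(benzyloxy)-6-(1-ethoxyvinyl)-5-hydroxybenzoate | O=C(OCc1ccccc1)c1c(C(=C)OCC)c(O)cc(OCc2ccccc2)c1OCc1ccccc1 | intermediate (not isolated)
9 | benzyl 2-acetyl-5,6-bis(benzyloxy)-3-hydroxybenzoate | CC(=O)c1c(O)cc(OCc2ccccc2)c(OCc2ccccc2)c1C(=O)OCc1ccccc1 | intermediate
10 | benzyl 5,6-bis(benzyloxy)-2-[(2E)-3-(dimethylamino)prop-2-enoyl]-3-hydroxybenzoate | CN(C)/C=C/C(=O)c1c(O)cc(OCc2ccccc2)c(OCc2ccccc2)c1C(=O)OCc1ccccc1 | intermediate (not isolated)
11 | benzyl 6,7-bis(benzyloxy)-4-oxo-4H-chromene-5-carboxylate | O=c1ccoc2cc(OCc3ccccc3)c(OCc3ccccc3)c(C(=O)OCc3ccccc3)c12 | intermediate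
12 | benzyl 6,7-bis(benzyloxy)-4-oxochromane-5-carboxylate | O=C1CCOc2cc(OCc3ccccc3)c(OCc3ccccc3)c(C(=O)OCc3ccccc3)c12 | intermediate
13 | benzyl 6,7-bis(benzyloxy)-4-[(tert-butyldimethylsilyl)oxy]-2H-chromene-5-carboxylate | CC(C)(C)[Si](C)(C)OC1=CCOc2cc(OCc3ccccc3)c(OCc3ccccc3)c(C(=O)OCc3ccccc3)c12 | intermediate
14 | ethyl 2-(2-methyl-1,3-dioxolan-2-yl)acetate | CCOC(=O)CC1(C)OCCO1 | starting material
15 | 2-(2-methyl-1,3-dioxolan-2-yl)acetic acid | OC(=O)CC1(C)OCCO1 | intermediate
16 | benzyl 2-acetyl-5,6-bis(benzyloxy)-3-{[2-(2-methyl-1,3-dioxolan-2-yl)acetyl]oxy}benzoate | CC(=O)c1c(OC(=O)CC2(C)OCCO2)cc(OCc2ccccc2)c(OCc2ccccc2)c1C(=O)OCc1ccccc1 | intermediate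
17 | benzyl 5,6-bis(benzyloxy)-3-hydroxy-2-[4-(2-methyl-1,3-dioxolan-2-yl)-3-oxobutanoyl]benzoate | CC1(CC(=O)CC(=O)c2c(O)cc(OCc3ccccc3)c(OCc3ccccc3)c2C(=O)OCc2ccccc2)OCCO1 | intermediate
18 | benzyl 5,6-bis(benzyloxy)-2-[2-bromo-4-(2-methyl-1,3-dioxolan-2-yl)-3-oxobutanoyl]-3-hydroxybenzoate (racemic at CHBr) | CC1(CC(=O)C(Br)C(=O)c2c(O)cc(OCc3ccccc3)c(OCc3ccccc3)c2C(=O)OCc2ccccc2)OCCO1 | intermediate (not isolated)
19 | benzyl 6,7-bis(benzyloxy)-3-bromo-2-[(2-methyl-1,3-dioxolan-2-yl)methyl]-4-oxo-4H-chromene-5-carboxylate | CC1(Cc2oc3cc(OCc4ccccc4)c(OCc4ccccc4)c(C(=O)OCc4ccccc4)c3c(=O)c2Br)OCCO1 | intermediate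
20 | benzyl 6,7-bis(benzyloxy)-3-formyl-2-[(2-methyl-1,3-dioxolan-2-yl)methyl]-4-oxo-4H-chromene-5-carboxylate | CC1(Cc2oc3cc(OCc4ccccc4)c(OCc4ccccc4)c(C(=O)OCc4ccccc4)c3c(=O)c2C=O)OCCO1 | intermediate
21 | 2,2,6-trimethyl-4H-1,3-dioxin-4-one | CC1=CC(=O)OC(C)(C)O1 | starting material
22 | 5-iodo-2,2,6-trimethyl-4H-1,3-dioxin-4-one | CC1=C(I)C(=O)OC(C)(C)O1 | intermediate
23 | (2,2,6-trimethyl-4-oxo-4H-1,3-dioxin-5-yl)magnesium chloride | CC1=C([Mg]Cl)C(=O)OC(C)(C)O1 | intermediate (not isolated)
24 | benzyl 6,7-bis(benzyloxy)-3-[(R)-hydroxy(2,2,6-trimethyl-4-oxo-4H-1,3-dioxin-5-yl)methyl]-2-[(2-methyl-1,3-dioxolan-2-yl)methyl]-4-oxo-4H-chromene-5-carboxylate | CC1(Cc2oc3cc(OCc4ccccc4)c(OCc4ccccc4)c(C(=O)OCc4ccccc4)c3c(=O)c2[C@@H](O)C2=C(C)OC(C)(C)OC2=O)OCCO1 | intermediate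
25 | benzyl (1R,3S)-7,8-bis(benzyloxy)-3-methoxy-3-methyl-10-oxo-1-(2,2,6-trimethyl-4-oxo-4H-1,3-dioxin-5-yl)-4,10-dihydro-1H,3H-pyrano[4,3-b]chromene-9-carboxylate (C3 epimer also carried) | C[C@@]1(OC)Cc2oc3cc(OCc4ccccc4)c(OCc4ccccc4)c(C(=O)OCc4ccccc4)c3c(=O)c2[C@@H](O1)C1=C(C)OC(C)(C)OC1=O | intermediate
26 | acetylketene: 25 with the dioxinone replaced at C1 by C(=C=O)C(=O)CH3, same configuration | C[C@@]1(OC)Cc2oc3cc(OCc4ccccc4)c(OCc4ccccc4)c(C(=O)OCc4ccccc4)c3c(=O)c2[C@@H](O1)C(C(C)=O)=C=O | intermediate (not isolated)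
27 | [4+2] adduct of 26 and 13: 6-silyloxy-5,6-dihydro-4-pyranone fused to the chromane (the two new ring-fusion centres undefined, lost on elimination) | C[C@@]1(OC)Cc2oc3cc(OCc4ccccc4)c(OCc4ccccc4)c(C(=O)OCc4ccccc4)c3c(=O)c2[C@@H](O1)C1=C(C)OC2(O[Si](C)(C)C(C)(C)C)C(C1=O)COc1cc(OCc3ccccc3)c(OCc3ccccc3)c(C(=O)OCc3ccccc3)c12 | intermediate (not isolated)
28 | benzyl (1S,3S)-7,8-bis(benzyloxy)-1-{8,9-bis(benzyloxy)-10-[(benzyloxy)carbonyl]-2-methyl-4-oxo-4H,5H-pyrano[3,2-c]chromen-3-yl}-3-methoxy-3-methyl-10-oxo-4,10-dihydro-1H,3H-pyrano[4,3-b]chromene-9-carboxylate | C[C@@]1(OC)Cc2oc3cc(OCc4ccccc4)c(OCc4ccccc4)c(C(=O)OCc4ccccc4)c3c(=O)c2[C@@H](O1)C1=C(C)OC2=C(C1=O)COc1cc(OCc3ccccc3)c(OCc3ccccc3)c(C(=O)OCc3ccccc3)c12 | intermediate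
29 | hemiketal: 28 with OH in place of OCH3 at C3, hydroxyl syn to the pyranone | C[C@@]1(O)Cc2oc3cc(OCc4ccccc4)c(OCc4ccccc4)c(C(=O)OCc4ccccc4)c3c(=O)c2[C@@H](O1)C1=C(C)OC2=C(C1=O)COc1cc(OCc3ccccc3)c(OCc3ccccc3)c(C(=O)OCc3ccccc3)c12 | intermediate (not isolated)
30 | hexabenzyl bis-ketal: the target with four O-benzyl ethers and two benzyl esters (west ketal R, carbinol S, alpha CH S, east ketal S) | C[C@@]12Cc3oc4cc(OCc5ccccc5)c(OCc5ccccc5)c(C(=O)OCc5ccccc5)c4c(=O)c3[C@@H](O1)[C@H]1C(=O)C3=C(O[C@@]1(C)O2)c1c(cc(OCc4ccccc4)c(OCc4ccccc4)c1C(=O)OCc1ccccc1)OC3 | intermediate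
31 | CNP0230818.1: 2,8-dioxabicyclo[3.3.1]nonane bis-ketal joining the fulvic-acid-type pyrano[4,3-b]chromenone and the citromycetin-type dihydropyrano[3,2-c]chromenone | C[C@@]12Cc3oc4cc(O)c(O)c(C(=O)O)c4c(=O)c3[C@@H](O1)[C@H]1C(=O)C3=C(O[C@@]1(C)O2)c1c(cc(O)c(O)c1C(=O)O)OC3 | target

**Step count and risks**

Total step count: 19. Longest linear sequence: 14 steps (steps 1–5, 10–13, 15–19). Steps 6–8, 9 and 14 are side branches.

Steps most likely to fail:

1. Step 18 (the proposed method). The hemiketal may not add to the weakly electrophilic pyranone, the closure may stay an incomplete equilibrium, or prolonged acid may ionise the carbinol or ketal C–O bonds and scramble the ring fusion or erode enantiopurity. Fallback with known chemistry: starting from 28, the same aqueous acid treatment is stopped at hemiketal 29, which is isolated and treated with NIS in CH2Cl2 at 0 °C. Iodonium attack at the nucleophilic alpha carbon of the pyranone and anti capture of the oxocarbenium ion by the hemiketal hydroxyl (iodoetherification of an enol ether) should close ring D irreversibly to the alpha-iodo hexabenzyl bis-ketal F1. Hydrogenation over Pd/C with Et3N then removes the iodine together with the six benzyl groups, and the route is rejoined at 31.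

2. Step 17 (key step). The ketene may be lost to self-condensation or to reversible internal capture by the chromone carbonyl or ketal oxygens before the hindered silyl enol ether reacts, and silanol loss may be slow. Fallback: starting from chromanone 12, condensation with morpholine (TiCl4, toluene, 0 to 23 °C) gives the morpholine enamine F2, a much stronger carbon nucleophile. Heating 25 with F2 in toluene at 100 °C should acylate the enamine carbon as soon as the ketene forms, and AcOH work-up closes the pyranone with loss of morpholine, rejoining the route at 28.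

3. Step 15. Transfer of the electron-poor alkenyl group from titanium may be slow, the reagent may enolise the C2 methylene of 20, or facial selectivity may be inadequate; the sense of induction is assigned by analogy, and the antipodal ligand would be used if it proved opposite. Fallback: Grignard 23 is added to aldehyde 20 without titanium (THF, −40 °C) to give the racemic carbinol F3. Dess–Martin periodinane oxidises it to the ketone F4. Reduction with (R)-Me-CBS and catecholborane (toluene, −78 °C), in which the 2-alkylchromonyl group with its fused benzo ring should act as the large substituent, rejoins the route at 24. Because the two flanks are similar, selectivity there is uncertain; mis-reduced material can be recycled through F4.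

**Further compounds**
F1 | step 18 | hexabenzyl bis-ketal with iodine on the ring-E alpha carbon, cis to the east ketal methyl | C[C@@]12Cc3oc4cc(OCc5ccccc5)c(OCc5ccccc5)c(C(=O)OCc5ccccc5)c4c(=O)c3[C@@H](O1)[C@@]1(I)C(=O)C3=C(O[C@@]1(C)O2)c1c(cc(OCc4ccccc4)c(OCc4ccccc4)c1C(=O)OCc1ccccc1)OC3
F2 | step 17 | benzyl 6,7-bis(benzyloxy)-4-(morpholin-4-yl)-2H-chromene-5-carboxylate | C1COCCN1C1=CCOc2cc(OCc3ccccc3)c(OCc3ccccc3)c(C(=O)OCc3ccccc3)c12
F3 | step 15 | racemic form of carbinol 24 | CC1(Cc2oc3cc(OCc4ccccc4)c(OCc4ccccc4)c(C(=O)OCc4ccccc4)c3c(=O)c2C(O)C2=C(C)OC(C)(C)OC2=O)OCCO1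
F4 | step 15 | benzyl 6,7-bis(benzyloxy)-2-[(2-methyl-1,3-dioxolan-2-yl)methyl]-4-oxo-3-[(2,2,6-trimethyl-4-oxo-4H-1,3-dioxin-5-yl)carbonyl]-4H-chromene-5-carboxylate | CC1(Cc2oc3cc(OCc4ccccc4)c(OCc4ccccc4)c(C(=O)OCc4ccccc4)c3c(=O)c2C(=O)C2=C(C)OC(C)(C)OC2=O)OCCO1
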